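**Strategy.** The route rests on cutting the C9–C10 bond of ring B (halimane numbering): C10 is the sp2 ring-fusion carbon of the C1=C10 alkene in ring A, and C9 is the adjacent quaternary carbon that carries the C20 methyl group. A 6-exo reductive Heck cyclisation of a ring A cyclohexenyl bromide (bromine on C10) onto a tethered 1,1-disubstituted alkene (C9=C20H2) closes ring B, creates the quaternary stereocentre C9 and turns the alkene methylene into the C20 methyl in one operation, leaving the alkene at C1=C10. The precursor is a monocyclic bromocyclohexene ester carrying C4, C5 and C8 and the finished epoxy alcohol side chain.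

Key step: step 15

Assumption: halimane numbering is used throughout (ring A = C1–C5 and C10, ring B = C5–C10, C17 on C8, C18 and ester carbon C19 on C4, C20 on C9, side chain C11–C16); the sense of induction in steps 5 and 8 is assigned from the accepted models, and the antipodal catalyst or auxiliary would be used if a model failed.

Step 1
Reactants: 1 (E)-3-[(tert-butyldimethylsilyl)oxy]-N,N-dimethylbuta-1,3-dien-1-amine; 2 methacrolein
Product: 4 (S)-1-methyl-4-oxocyclohex-2-ene-1-carbaldehyde, via cycloadduct 3 (not isolated)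
Conditions: (salen)CrSbF6 (cat.; the antipode that furnishes the (S)-enone; salen = N,N'-bis(3,5-di-tert-butylsalicylidene)-trans-cyclohexane-1,2-diamine dianion, trivalent chromium), 4 Å MS, CH2Cl2, −40 °C; then AcCl, CH2Cl2/Et2O, −78 °C
Reagents that add atoms: none
Why: Catalytic asymmetric Diels–Alder reaction of an amino siloxy diene with an α-substituted acrolein, in which the chiral Lewis acid binds the aldehyde and shields one face to set quaternary C4, followed by N-acylation-triggered elimination to the enone.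

Step 2
Reactants: 4 (S)-1-methyl-4-oxocyclohex-2-ene-1-carbaldehyde
Product: 5 (S)-1-methyl-4-oxocyclohex-2-ene-1-carboxylic acid
Conditions: NaClO2, NaH2PO4, 2-methylbut-2-ene, t-BuOH/H2O, 0 °C to rt
Reagents that add atoms: sodium chlorite, [Na+].[O-]Cl=O
Why: Pinnick oxidation should convert the non-enolisable aldehyde to the acid without touching the enone, the hypochlorite being scavenged by the alkene additive.

Step 3
Reactants: 5 (S)-1-methyl-4-oxocyclohex-2-ene-1-carboxylic acid
Product: 6 methyl (S)-1-methyl-4-oxocyclohex-2-ene-1-carboxylate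
Conditions: TMSCHN2, PhMe/MeOH, 0 °C
Reagents that add atoms: (trimethylsilyl)diazomethane, C[Si](C)(C)C=[N+]=[N-]
Why: Diazoalkane esterification methylates the hindered carboxylic acid at oxygen under neutral conditions, so the quaternary centre is not at risk.

Step 4
Reactants: 6 methyl (S)-1-methyl-4-oxocyclohex-2-ene-1-carboxylate
Product: 8 methyl (S)-3-bromo-1-methyl-4-oxocyclohex-2-ene-1-carboxylate, via dibromide 7 (not isolated)
Conditions: Br2, CH2Cl2, 0 °C; then Et3N, 0 °C to rt
Reagents that add atoms: bromine, BrBr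
Why: Bromination–dehydrobromination of an enone, in which anti addition of bromine and E1cB loss of HBr from the α-carbon should give the 2-bromoenone with bromine on C10 only.

Step 5
Reactants: 8 methyl (S)-3-bromo-1-methyl-4-oxocyclohex-2-ene-1-carboxylate
Product: 9 methyl (1S,4R)-3-bromo-4-hydroxy-1-methylcyclohex-2-ene-1-carboxylate
Conditions: (S)-2-methyl-CBS-oxazaborolidine (cat.), BH3·SMe2, THF, −20 °C
Reagents that add atoms: none
Why: Corey–Bakshi–Shibata reduction, in which the bromoalkenyl arm acts as the large group so that the (S)-catalyst delivers hydride to the α-face and places the C1 hydroxyl cis to the ester, overriding the remote C4 centre.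

Step 6
Reactants: 9 methyl (1S,4R)-3-bromo-4-hydroxy-1-methylcyclohex-2-ene-1-carboxylate
Product: 12 methyl (1S,2S)-3-bromo-2-(2-hydroxyethyl)-1-methylcyclohex-3-ene-1-carboxylate, via vinyl ether 10 (not isolated), via aldehyde 11 (not isolated)
Conditions: Hg(OAc)2 (cat.), ethyl vinyl ether/PhMe, sealed tube, 45 °C then 170 °C; cool, MeOH, NaBH4, 0 °C
Reagents that add atoms: ethyl vinyl ether, C=COCC
Why: Mercury-catalysed transvinylation and thermal Claisen rearrangement, whose suprafacial [3,3] shift forms the C5–C6 bond on the face that held the C1–O bond (cis to the ester) and moves the alkene to C1=C10 with bromine kept on C10, followed by borohydride reduction of the aldehyde in the same pot.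

Step 7
Reactants: 12 methyl (1S,2S)-3-bromo-2-(2-hydroxyethyl)-1-methylcyclohex-3-ene-1-carboxylate
Product: 13 methyl (1S,2S)-3-bromo-1-methyl-2-{2-[(trifluoromethanesulfonyl)oxy]ethyl}cyclohex-3-ene-1-carboxylate
Conditions: Tf2O, 2,6-lutidine, CH2Cl2, −78 °C
Reagents that add atoms: trifluoromethanesulfonic anhydride, O=S(=O)(OS(=O)(=O)C(F)(F)F)C(F)(F)F
Why: Sulfonylation of the primary alcohol gives an alkyl triflate reactive enough for an imide enolate, and it is used at once in the cold to outrun lactonisation onto the neighbouring ester.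

Step 8
Reactants: 13 methyl (1S,2S)-3-bromo-1-methyl-2-{2-[(trifluoromethanesulfonyl)oxy]ethyl}cyclohex-3-ene-1-carboxylate; 14 (S)-4-benzyl-3-propanoyl-1,3-oxazolidin-2-one
Product: 15 methyl (1S,2S)-2-{(3R)-4-[(4S)-4-benzyl-2-oxo-1,3-oxazolidin-3-yl]-3-methyl-4-oxobutyl}-3-bromo-1-methylcyclohex-3-ene-1-carboxylate
Conditions: 14, NaN(SiMe3)2, THF, −78 °C; then 13, −78 to −40 °C
Reagents that add atoms: none
Why: Evans asymmetric alkylation, in which the chelated (Z)-sodium enolate is alkylated on the face away from the benzyl group and so sets C8 as (R).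

Step 9
Reactants: 15 methyl (1S,2S)-2-{(3R)-4-[(4S)-4-benzyl-2-oxo-1,3-oxazolidin-3-yl]-3-methyl-4-oxobutyl}-3-bromo-1-methylcyclohex-3-ene-1-carboxylate
Product: 16 methyl (1S,2S)-3-bromo-2-{(3R)-4-[methoxy(methyl)amino]-3-methyl-4-oxobutyl}-1-methylcyclohex-3-ene-1-carboxylate
Conditions: MeNH(OMe)·HCl, Me3Al, CH2Cl2, −10 to 0 °C
Reagents that add atoms: N,O-dimethylhydroxylamine hydrochloride, CNOC.Cl
Why: Aluminium amide transamidation cleaves the exocyclic imide carbonyl selectively, the α-quaternary methyl ester being too hindered to react, and gives the Weinreb amide without epimerising C8.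

Step 10
Reactants: 16 methyl (1S,2S)-3-bromo-2-{(3R)-4-[methoxy(methyl)amino]-3-methyl-4-oxobutyl}-1-methylcyclohex-3-ene-1-carboxylate; 17 (4-bromobut-1-yn-1-yl)trimethylsilane
Product: 19 methyl (1S,2S)-3-bromo-1-methyl-2-[(3R)-3-methyl-4-oxo-8-(trimethylsilyl)oct-7-yn-1-yl]cyclohex-3-ene-1-carboxylate, via Grignard reagent 18 (not isolated)
Conditions: 17, Mg, THF, rt; then 16, THF, 0 °C; aq. NH4Cl
Reagents that add atoms: none
Why: Weinreb ketone synthesis, in which the chelated tetrahedral adduct stops at the ketone stage and the Grignard reagent spares the vinyl bromide and the hindered ester.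

Step 11
Reactants: 19 methyl (1S,2S)-3-bromo-1-methyl-2-[(3R)-3-methyl-4-oxo-8-(trimethylsilyl)oct-7-yn-1-yl]cyclohex-3-ene-1-carboxylate
Product: 20 methyl (1S,2S)-3-bromo-1-methyl-2-[(3R)-3-methyl-4-methylidene-8-(trimethylsilyl)oct-7-yn-1-yl]cyclohex-3-ene-1-carboxylate
Conditions: Zn, CH2Br2, TiCl4, THF/CH2Cl2, 0 °C to rt
Reagents that add atoms: dibromomethane, BrCBr
Why: Takai–Lombardo methylenation uses a non-basic gem-dimetallic reagent that converts the ketone, not the ester, into the 1,1-disubstituted alkene without epimerising the adjacent C8.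

Step 12
Reactants: 20 methyl (1S,2S)-3-bromo-1-methyl-2-[(3R)-3-methyl-4-methylidene-8-(trimethylsilyl)oct-7-yn-1-yl]cyclohex-3-ene-1-carboxylate
Product: 21 methyl (1S,2S)-3-bromo-1-methyl-2-[(3R)-3-methyl-4-methylideneoct-7-yn-1-yl]cyclohex-3-ene-1-carboxylate
Conditions: K2CO3, MeOH, rt
Reagents that add atoms: none
Why: Base-mediated methanolysis of the alkynyl C–Si bond (protodesilylation) frees the terminal alkyne, and the methyl ester is invariant to methoxide exchange.

Step 13
Reactants: 21 methyl (1S,2S)-3-bromo-1-methyl-2-[(3R)-3-methyl-4-methylideneoct-7-yn-1-yl]cyclohex-3-ene-1-carboxylate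
Product: 23 methyl (1S,2S)-3-bromo-2-[(3R,7E)-9-hydroxy-3,7-dimethyl-4-methylidenenon-7-en-1-yl]-1-methylcyclohex-3-ene-1-carboxylate, via alkenylalane 22 (not isolated)
Conditions: Me3Al, Cp2ZrCl2 (cat.), CH2Cl2, 0 °C to rt; then n-BuLi, hexane/THF, −78 °C; (CH2O)n, −78 °C to rt
Reagents that add atoms: trimethylaluminium, C[Al](C)C; paraformaldehyde (as formaldehyde), C=O
Why: Negishi zirconium-catalysed methylalumination adds methyl and aluminium syn across the terminal alkyne with methyl on the internal carbon, and hydroxymethylation of the derived alanate gives the (E)-trisubstituted allylic alcohol.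

Step 14
Reactants: 23 methyl (1S,2S)-3-bromo-2-[(3R,7E)-9-hydroxy-3,7-dimethyl-4-methylidenenon-7-en-1-yl]-1-methylcyclohex-3-ene-1-carboxylate
Product: 24 methyl (1S,2S)-3-bromo-2-{(3R)-5-[(2R,3R)-3-(hydroxymethyl)-2-methyloxiran-2-yl]-3-methyl-4-methylidenepentyl}-1-methylcyclohex-3-ene-1-carboxylate
Conditions: Ti(OiPr)4 (cat.), D-(−)-diethyl tartrate (cat.), t-BuOOH, 4 Å MS, CH2Cl2, −20 °C
Reagents that add atoms: tert-butyl hydroperoxide, CC(C)(C)OO
Why: Sharpless asymmetric epoxidation, in which the titanium tartrate complex epoxidises only the allylic alcohol and D-(−)-tartrate delivers oxygen to the face that gives the (13R,14R)-oxirane from the (E)-alkene.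

Step 15
Reactants: 24 methyl (1S,2S)-3-bromo-2-{(3R)-5-[(2R,3R)-3-(hydroxymethyl)-2-methyloxiran-2-yl]-3-methyl-4-methylidenepentyl}-1-methylcyclohex-3-ene-1-carboxylate
Product: 25 methyl (1S,5S,6R,8aR)-5-{2-[(2R,3R)-3-(hydroxymethyl)-2-methyloxiran-2-yl]ethyl}-1,5,6-trimethyl-1,2,3,5,6,7,8,8a-octahydronaphthalene-1-carboxylate (CNP0324371.2)
Conditions: Pd(OAc)2 (cat.), PPh3, HCO2Na, Et4NCl, DMF, 80 °C
Reagents that add atoms: none
Why: Oxidative addition of zerovalent palladium into the C10–Br bond, syn carbopalladation of the C9=C20 alkene and formate-mediated hydride transfer (decarboxylation, then C–H reductive elimination) at the neopentyl alkylpalladium, which has no β-hydrogen, close ring B and form the C20 methyl. The closest known reaction type is the reductive Heck cyclisation (cyclisation–hydride capture) that builds quaternary carbons from aryl or alkenyl halides and 1,1-disubstituted alkenes. Ring B closes in the 6-exo-trig mode by C9–C10 bond formation, since 7-endo closure would need attack at the unsubstituted alkene terminus with palladium ending on a tertiary carbon. The new stereocentre C9 is controlled by the existing centres C5 and C8: insertion needs the alkene eclipsed with the C10–Pd bond, which puts the palladium-bearing C20 axial on the forming chair, and only the chair with the C8 methyl and the C5–C4 bond equatorial places that axial carbon cis to H-5 and to the C8 methyl, as the target requires. The step needs insertion to win over direct reduction of the alkenylpalladium and over any further insertion; the intramolecular 6-exo pathway and the absence of any other alkene or alkyne in the substrate (the side chain is already epoxidised) should secure this, while the bromide position fixes the alkene at C1=C10.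

**Compound list**

1 | (E)-3-[(tert-butyldimethylsilyl)oxy]-N,N-dimethylbuta-1,3-dien-1-amine | CN(C)/C=C/C(=C)O[Si](C)(C)C(C)(C)C | starting material
2 | methacrolein (2-methylprop-2-enal) | CC(=C)C=O | starting material
3 | (1S,2R)-4-[(tert-butyldimethylsilyl)oxy]-2-(dimethylamino)-1-methylcyclohex-3-ene-1-carbaldehyde (endo cycloadduct) | O=C[C@@]1(C)CCC(O[Si](C)(C)C(C)(C)C)=C[C@H]1N(C)C | intermediate
4 | (S)-1-methyl-4-oxocyclohex-2-ene-1-carbaldehyde | O=C[C@@]1(C)CCC(=O)C=C1 | intermediate
5 | (S)-1-methyl-4-oxocyclohex-2-ene-1-carboxylic acid | OC(=O)[C@@]1(C)CCC(=O)C=C1 | intermediate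
6 | methyl (S)-1-methyl-4-oxocyclohex-2-ene-1-carboxylate | COC(=O)[C@@]1(C)CCC(=O)C=C1 | intermediate
7 | methyl (1R,2R,3R)-2,3-dibromo-1-methyl-4-oxocyclohexane-1-carboxylate (trans-dibromide; one anti adduct drawn, either converges on 8) | COC(=O)[C@@]1(C)CCC(=O)[C@@H](Br)[C@@H]1Br | intermediate
8 | methyl (S)-3-bromo-1-methyl-4-oxocyclohex-2-ene-1-carboxylate | COC(=O)[C@@]1(C)CCC(=O)C(Br)=C1 | intermediate
9 | methyl (1S,4R)-3-bromo-4-hydroxy-1-methylcyclohex-2-ene-1-carboxylate (hydroxyl cis to ester) | COC(=O)[C@@]1(C)CC[C@@H](O)C(Br)=C1 | intermediate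
10 | methyl (1S,4R)-3-bromo-4-(ethenyloxy)-1-methylcyclohex-2-ene-1-carboxylate | COC(=O)[C@@]1(C)CC[C@@H](OC=C)C(Br)=C1 | intermediate
11 | methyl (1S,2S)-3-bromo-1-methyl-2-(2-oxoethyl)cyclohex-3-ene-1-carboxylate | COC(=O)[C@@]1(C)CCC=C(Br)[C@H]1CC=O | intermediate
12 | methyl (1S,2S)-3-bromo-2-(2-hydroxyethyl)-1-methylcyclohex-3-ene-1-carboxylate | COC(=O)[C@@]1(C)CCC=C(Br)[C@H]1CCO | intermediate
13 | methyl (1S,2S)-3-bromo-1-methyl-2-{2-[(trifluoromethanesulfonyl)oxy]ethyl}cyclohex-3-ene-1-carboxylate | COC(=O)[C@@]1(C)CCC=C(Br)[C@H]1CCOS(=O)(=O)C(F)(F)F | intermediate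
14 | (S)-4-benzyl-3-propanoyl-1,3-oxazolidin-2-one | CCC(=O)N1C(=O)OC[C@@H]1Cc1ccccc1 | starting material
15 | methyl (1S,2S)-2-{(3R)-4-[(4S)-4-benzyl-2-oxo-1,3-oxazolidin-3-yl]-3-methyl-4-oxobutyl}-3-bromo-1-methylcyclohex-3-ene-1-carboxylate | COC(=O)[C@@]1(C)CCC=C(Br)[C@H]1CC[C@@H](C)C(=O)N1C(=O)OC[C@@H]1Cc1ccccc1 | intermediate
16 | methyl (1S,2S)-3-bromo-2-{(3R)-4-[methoxy(methyl)amino]-3-methyl-4-oxobutyl}-1-methylcyclohex-3-ene-1-carboxylate | COC(=O)[C@@]1(C)CCC=C(Br)[C@H]1CC[C@@H](C)C(=O)N(C)OC | intermediate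
17 | (4-bromobut-1-yn-1-yl)trimethylsilane | C[Si](C)(C)C#CCCBr | starting material
18 | [4-(trimethylsilyl)but-3-yn-1-yl]magnesium bromide | C[Si](C)(C)C#CCC[Mg]Br | intermediate
19 | methyl (1S,2S)-3-bromo-1-methyl-2-[(3R)-3-methyl-4-oxo-8-(trimethylsilyl)oct-7-yn-1-yl]cyclohex-3-ene-1-carboxylate | COC(=O)[C@@]1(C)CCC=C(Br)[C@H]1CC[C@@H](C)C(=O)CCC#C[Si](C)(C)C | intermediate
20 | methyl (1S,2S)-3-bromo-1-methyl-2-[(3R)-3-methyl-4-methylidene-8-(trimethylsilyl)oct-7-yn-1-yl]cyclohex-3-ene-1-carboxylate | COC(=O)[C@@]1(C)CCC=C(Br)[C@H]1CC[C@@H](C)C(=C)CCC#C[Si](C)(C)C | intermediate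
21 | methyl (1S,2S)-3-bromo-1-methyl-2-[(3R)-3-methyl-4-methylideneoct-7-yn-1-yl]cyclohex-3-ene-1-carboxylate | COC(=O)[C@@]1(C)CCC=C(Br)[C@H]1CC[C@@H](C)C(=C)CCC#C | intermediate
22 | (E)-alkenyl(dimethyl)alane from syn methylalumination of 21 (aluminium on C14, methyl on C13) | COC(=O)[C@@]1(C)CCC=C(Br)[C@H]1CC[C@@H](C)C(=C)CC/C(C)=C/[Al](C)C | intermediate
23 | methyl (1S,2S)-3-bromo-2-[(3R,7E)-9-hydroxy-3,7-dimethyl-4-methylidenenon-7-en-1-yl]-1-methylcyclohex-3-ene-1-carboxylate | COC(=O)[C@@]1(C)CCC=C(Br)[C@H]1CC[C@@H](C)C(=C)CC/C(C)=C/CO | intermediate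
24 | methyl (1S,2S)-3-bromo-2-{(3R)-5-[(2R,3R)-3-(hydroxymethyl)-2-methyloxiran-2-yl]-3-methyl-4-methylidenepentyl}-1-methylcyclohex-3-ene-1-carboxylate | COC(=O)[C@@]1(C)CCC=C(Br)[C@H]1CC[C@@H](C)C(=C)CC[C@@]1(C)O[C@@H]1CO | intermediate
25 | methyl (1S,5S,6R,8aR)-5-{2-[(2R,3R)-3-(hydroxymethyl)-2-methyloxiran-2-yl]ethyl}-1,5,6-trimethyl-1,2,3,5,6,7,8,8a-octahydronaphthalene-1-carboxylate (CNP0324371.2) | COC(=O)[C@@]1(C)CCC=C2[C@H]1CC[C@@H](C)[C@]2(C)CC[C@@]1(C)O[C@@H]1CO | target

**Step count.** Total: 15 steps. Longest linear sequence: 15 steps (steps 1–15; compounds 1, 2, 14 and 17 are purchased).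

**Steps most likely to fail, with fallbacks**

Risk 1 (step 15): the unprotected epoxy alcohol may not survive the hot, basic, reducing palladium medium (Payne-type isomerisation or opening of the oxirane), and a slow insertion into the hindered alkene would let formate reduce the alkenylpalladium before ring closure. The fallback closes ring B before the oxirane exists. It sets out from allylic alcohol 23, which is submitted to the same 6-exo cyclisation with hydride capture (Pd(OAc)2, PPh3, excess HCO2Na, Et4NCl, DMF). Hydride capture must there outrun a second insertion into the C13=C14 alkene. The product is methyl (1S,5S,6R,8aR)-5-[(3E)-5-hydroxy-3-methylpent-3-en-1-yl]-1,5,6-trimethyl-1,2,3,5,6,7,8,8a-octahydronaphthalene-1-carboxylate F1. Sharpless epoxidation of the allylic alcohol of F1 (Ti(OiPr)4, D-(−)-diethyl tartrate, t-BuOOH), to which the hindered ring alkene is inert, then comes back to the route at 25.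

Risk 2 (step 6): the thermal [3,3] shift may be too slow at C5, which lies next to quaternary C4, so that loss of the allylic oxygen by elimination or decomposition of the vinyl ether competes at the temperature required. The fallback is an ester enolate rearrangement that runs far below that temperature. It sets out from alcohol 9, which is acetylated (Ac2O, DMAP, pyridine) to methyl (1S,4R)-4-(acetyloxy)-3-bromo-1-methylcyclohex-2-ene-1-carboxylate F2. Ireland–Claisen rearrangement (LiN(iPr)2, t-BuMe2SiCl, THF/DMPU, −78 to 60 °C, then aqueous acid) should give 2-[(1S,6S)-2-bromo-6-(methoxycarbonyl)-6-methylcyclohex-2-en-1-yl]acetic acid F3 with the same suprafacial transfer of configuration. Chemoselective reduction of the free acid in the presence of the methyl ester (BH3·THF, 0 °C) comes back to the route at 12.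

Risk 3 (step 13): trimethylaluminium or the butyllithium used to form the alanate may attack the methyl ester or exchange the vinyl bromide, and the methylalumination may lose regiocontrol on this functionalised alkyne. The fallback brings in the side chain complete, with the allylic oxygen silyl-protected, so that no organoaluminium chemistry is run on the ester-bearing intermediate. The side-chain bromide is made from purchased 4-[(tert-butyldimethylsilyl)oxy]but-1-yne:
- methylalumination and hydroxymethylation (Me3Al, Cp2ZrCl2; n-BuLi; (CH2O)n) give (2E)-5-{[tert-butyl(dimethyl)silyl]oxy}-3-methylpent-2-en-1-ol F4;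
- silylation (t-BuPh2SiCl, imidazole) gives tert-butyl{[(2E)-5-{[tert-butyl(dimethyl)silyl]oxy}-3-methylpent-2-en-1-yl]oxy}diphenylsilane F5;
- selective cleavage of the primary t-BuMe2Si ether (pyridinium p-toluenesulfonate, MeOH) gives (3E)-5-{[tert-butyl(diphenyl)silyl]oxy}-3-methylpent-3-en-1-ol F6;
- Appel bromination (CBr4, PPh3) gives {[(2E)-5-bromo-3-methylpent-2-en-1-yl]oxy}(tert-butyl)diphenylsilane F7.

The fallback then sets out from Weinreb amide 16. Addition of the Grignard reagent [(3E)-5-{[tert-butyl(diphenyl)silyl]oxy}-3-methylpent-3-en-1-yl]magnesium bromide F8 (from F7 and Mg) gives methyl (1S,2S)-3-bromo-2-[(3R,7E)-9-{[tert-butyl(diphenyl)silyl]oxy}-3,7-dimethyl-4-oxonon-7-en-1-yl]-1-methylcyclohex-3-ene-1-carboxylate F9. Methylenation (Zn, CH2Br2, TiCl4) gives methyl (1S,2S)-3-bromo-2-[(3R,7E)-9-{[tert-butyl(diphenyl)silyl]oxy}-3,7-dimethyl-4-methylidenenon-7-en-1-yl]-1-methylcyclohex-3-ene-1-carboxylate F10, and desilylation (Bu4NF, THF) comes back to the route at 23.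

Further compounds
F1 | step 15 | methyl (1S,5S,6R,8aR)-5-[(3E)-5-hydroxy-3-methylpent-3-en-1-yl]-1,5,6-trimethyl-1,2,3,5,6,7,8,8a-octahydronaphthalene-1-carboxylate | COC(=O)[C@@]1(C)CCC=C2[C@H]1CC[C@@H](C)[C@]2(C)CC/C(C)=C/CO
F2 | step 6 | methyl (1S,4R)-4-(acetyloxy)-3-bromo-1-methylcyclohex-2-ene-1-carboxylate | COC(=O)[C@@]1(C)CC[C@@H](OC(C)=O)C(Br)=C1
F3 | step 6 | 2-[(1S,6S)-2-bromo-6-(methoxycarbonyl)-6-methylcyclohex-2-en-1-yl]acetic acid | COC(=O)[C@@]1(C)CCC=C(Br)[C@H]1CC(O)=O
F4 | step 13 | (2E)-5-{[tert-butyl(dimethyl)silyl]oxy}-3-methylpent-2-en-1-ol | CC(C)(C)[Si](C)(C)OCC/C(C)=C/CO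
F5 | step 13 | tert-butyl{[(2E)-5-{[tert-butyl(dimethyl)silyl]oxy}-3-methylpent-2-en-1-yl]oxy}diphenylsilane | CC(C)(C)[Si](C)(C)OCC/C(C)=C/CO[Si](c1ccccc1)(c1ccccc1)C(C)(C)C
F6 | step 13 | (3E)-5-{[tert-butyl(diphenyl)silyl]oxy}-3-methylpent-3-en-1-ol | OCC/C(C)=C/CO[Si](c1ccccc1)(c1ccccc1)C(C)(C)C
F7 | step 13 | {[(2E)-5-bromo-3-methylpent-2-en-1-yl]oxy}(tert-butyl)diphenylsilane | BrCC/C(C)=C/CO[Si](c1ccccc1)(c1ccccc1)C(C)(C)C
F8 | step 13 | [(3E)-5-{[tert-butyl(diphenyl)silyl]oxy}-3-methylpent-3-en-1-yl]magnesium bromide | Br[Mg]CC/C(C)=C/CO[Si](c1ccccc1)(c1ccccc1)C(C)(C)C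
F9 | step 13 | methyl (1S,2S)-3-bromo-2-[(3R,7E)-9-{[tert-butyl(diphenyl)silyl]oxy}-3,7-dimethyl-4-oxonon-7-en-1-yl]-1-methylcyclohex-3-ene-1-carboxylate | COC(=O)[C@@]1(C)CCC=C(Br)[C@H]1CC[C@@H](C)C(=O)CC/C(C)=C/CO[Si](c1ccccc1)(c1ccccc1)C(C)(C)C
F10 | step 13 | methyl (1S,2S)-3-bromo-2-[(3R,7E)-9-{[tert-butyl(diphenyl)silyl]oxy}-3,7-dimethyl-4-methylidenenon-7-en-1-yl]-1-methylcyclohex-3-ene-1-carboxylate | COC(=O)[C@@]1(C)CCC=C(Br)[C@H]1CC[C@@H](C)C(=C)CC/C(C)=C/CO[Si](c1ccccc1)(c1ccccc1)C(C)(C)C
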